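**Plan**

1. Retrosynthetic cuts: the pyranone ring C of the flavone (O1–C2 by cyclodehydration, C3–aroyl by acyl transfer, C4–C4a by aryl–acyl union), the D4–C(=O) bond to ring E, the D3–D4 bond of the cyclohexene, the C–C bond at the carbinol carbon of a δ-lactone, and the benzylic C–C bond of a malonate Michael adduct.
2. Enabling feature: ring D is a cyclohexene (D1 methyl-bearing sp2 carbon, D2 sp2 CH, D3 CH on flavone C8, D4 CH bearing the aroyl carbon, D5 CH bearing the 4-hydroxyphenyl ring, D6 CH2). Its D4 carbonyl stands γ,δ to the D1=D2 bond (O=C–D4–D3–D2=D1), the imprint of a Claisen shift, so ring D is traced back to the enolate of a 4-aryl-6-methyl-6-(2-arylethenyl) δ-lactone.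
3. Forward order: Michael adduct, keto ester, δ-lactone (alkenylcerium addition and lactonisation), ring D by Ireland–Claisen ring contraction, ring E ketone via aldehyde and aryllithium, acyl chain on the phloroglucinol ring, ring C closed last, global deprotection.
4. Stereochemistry: D5 comes from the organocatalytic Michael addition; D3 (and D4, first cis) are relayed through the boat transition state of the (E)-alkenyl trans-lactone; D4 is then inverted by base to the all-equatorial arrangement.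

Key step: step 8

Assumption: the amine catalyst of step 2 is chosen to give the (S) adduct, and 5-methylhex-4-enal (27) is treated as a purchasable reagent.

Abbreviations: MOM = methoxymethyl; allyl = prop-2-en-1-yl; prenyl = 3-methylbut-2-en-1-yl; DMP = 1,1,1-triacetoxy-1,2-benziodoxol-3(1H)-one.

**Step 1**
Reactants: 1 (E)-4-(4-hydroxyphenyl)but-3-en-2-one
Product: 2 (E)-4-[4-(methoxymethoxy)phenyl]but-3-en-2-one
Conditions: MOMCl, i-Pr2NEt, CH2Cl2, 0 °C → rt
Reagents that add atoms: chloromethyl methyl ether (MOMCl), COCCl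
Why: Base-mediated O-alkylation of the phenol (acetal ether formation) removes the only acidic proton before the enolate and organometallic steps.

**Step 2**
Reactants: 2 (E)-4-[4-(methoxymethoxy)phenyl]but-3-en-2-one; 3 dimethyl malonate
Product: 4 dimethyl 2-[(1S)-1-[4-(methoxymethoxy)phenyl]-3-oxobutyl]malonate
Conditions: 9-amino-9-deoxy-epi-quinidine or 9-amino-9-deoxy-epi-quinine (20 mol %, whichever pseudo-enantiomer delivers the (S) adduct), PhCO2H (40 mol %), 3 (3 equiv), THF, rt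
Reagents that add atoms: none
Why: Asymmetric Michael addition under iminium activation; the chiral primary amine condenses with the enone and shields one face, so malonate should add to the other and set the future D5 centre as (S).

**Step 3**
Reactants: 4 dimethyl 2-[(1S)-1-[4-(methoxymethoxy)phenyl]-3-oxobutyl]malonate
Product: 5 methyl (3S)-3-[4-(methoxymethoxy)phenyl]-5-oxohexanoate
Conditions: LiCl, H2O, DMSO, 140 °C
Reagents that add atoms: none
Why: Krapcho dealkoxycarbonylation removes one ester under neutral conditions; the stereocentre is β to both carbonyl groups and cannot epimerise.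

**Step 4**
Reactants: 6 2,4,6-trihydroxybenzaldehyde
Product: 7 2,6-dihydroxy-4-(methoxymethoxy)benzaldehyde
Conditions: MOMCl (1.0 equiv), i-Pr2NEt (1.1 equiv), THF, 0 °C
Reagents that add atoms: chloromethyl methyl ether (MOMCl), COCCl
Why: Selective O-alkylation of the most acidic phenol; the 4-OH is para to the aldehyde and not hydrogen-bonded, whereas the two ortho phenols are chelated to the carbonyl and react later.

**Step 5**
Reactants: 7 2,6-dihydroxy-4-(methoxymethoxy)benzaldehyde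
Product: 8 2,6-bis(allyloxy)-4-(methoxymethoxy)benzaldehyde
Conditions: allyl bromide (2.5 equiv), K2CO3, DMF, 50 °C
Reagents that add atoms: allyl bromide, C=CCBr
Why: Williamson etherification of both chelated phenols gives a symmetrical ring whose two ortho oxygens can later be freed by zerovalent palladium without touching MOM ethers.

**Step 6**
Reactants: 8 2,6-bis(allyloxy)-4-(methoxymethoxy)benzaldehyde
Product: 9 2-[(E)-2-iodoethenyl]-5-(methoxymethoxy)-1,3-bis(allyloxy)benzene
Conditions: CrCl2 (6 equiv), CHI3 (2 equiv), THF, 0 °C → rt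
Reagents that add atoms: iodoform, IC(I)I
Why: Takai olefination; the geminal dichromium reagent adds to the aldehyde and anti-eliminates, which for aryl aldehydes should give the (E)-alkenyl iodide.

**Step 7**
Reactants: 9 2-[(E)-2-iodoethenyl]-5-(methoxymethoxy)-1,3-bis(allyloxy)benzene; 5 methyl (3S)-3-[4-(methoxymethoxy)phenyl]-5-oxohexanoate
Product: 13 (4S,6R)-6-{(E)-2-[2,6-bis(allyloxy)-4-(methoxymethoxy)phenyl]ethenyl}-4-[4-(methoxymethoxy)phenyl]-6-methyloxan-2-one (4-aryl trans to the 6-alkenyl group), via vinyllithium 10 (not isolated), via alkenylcerium dichloride 11 (not isolated), via hydroxy ester alkoxide 12 (not isolated)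
Conditions: 9, t-BuLi (2.0 equiv), Et2O, −78 °C; CeCl3, THF, −78 °C; then 5, −78 °C → rt; chromatography on Et3N-washed SiO2
Reagents that add atoms: none
Why: Iodine–lithium exchange and transmetalation give a weakly basic alkenylcerium reagent that adds to the methyl ketone rather than enolising it or attacking the ester, and the tertiary alkoxide closes the δ-lactone by expelling methoxide; the remote C3 centre gives little 1,3-induction, so both C6 epimers are expected and the (4S,6R) isomer is separated and carried on.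

**Step 8**
Reactants: 13 (4S,6R)-6-{(E)-2-[2,6-bis(allyloxy)-4-(methoxymethoxy)phenyl]ethenyl}-4-[4-(methoxymethoxy)phenyl]-6-methyloxan-2-one
Product: 16 (1S,2R,6S)-2-[2,6-bis(allyloxy)-4-(methoxymethoxy)phenyl]-6-[4-(methoxymethoxy)phenyl]-4-methylcyclohex-3-ene-1-carboxylic acid (all-cis), via silyl ketene acetal 14 (not isolated), via trimethylsilyl ester 15 (not isolated)
Conditions: Me3SiCl/Et3N, KN(SiMe3)2, THF, −78 °C; then toluene, rt → 70 °C; K2CO3, MeOH/H2O, then pH 5 buffer
Reagents that add atoms: none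
Why: KN(SiMe3)2 removes the C3 proton and Me3SiCl traps the enolate as the cyclic ketene acetal 14, whose O–C=C unit and C6 alkenyl group make up the 1,5-diene of an Ireland–Claisen rearrangement. On warming, the ketene acetal carbon (future D4) bonds to the aryl-bearing alkene terminus (future D3) while the tertiary allylic C6–O bond breaks, a concerted suprafacial [3,3] shift of the kind known to contract alkenyl lactones to cycloalkene carboxylic acids. Ring D closes as a six-membered carbocycle inside the sigmatropic array rather than by a polar exo or endo attack: the two termini are tied by the C4–C5 bridge, so the transition state must be a boat resembling bicyclo[2.2.2]octane, and the former lactone carbonyl is left outside the ring as silyl ester 15, hydrolysed to 16 on work-up. At D4 the ring-locked ketene acetal geometry places the carboxyl cis to the D5 aryl group, and at D3 the (E)-alkene within the boat places its aryl group on the same face, the absolute sense being relayed from C4 and the consumed C6 centre of 13. The step needs stereospecificity rather than a choice between transition states, since a chair is geometrically impossible, and the buffered basic medium keeps the ionisable tertiary allylic ester intact; the cis D4 centre is corrected in step 10.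

**Step 9**
Reactants: 16 (1S,2R,6S)-2-[2,6-bis(allyloxy)-4-(methoxymethoxy)phenyl]-6-[4-(methoxymethoxy)phenyl]-4-methylcyclohex-3-ene-1-carboxylic acid
Product: 17 [(1S,2R,6S)-2-[2,6-bis(allyloxy)-4-(methoxymethoxy)phenyl]-6-[4-(methoxymethoxy)phenyl]-4-methylcyclohex-3-en-1-yl]methanol
Conditions: LiAlH4, THF, 0 → 40 °C
Reagents that add atoms: none
Why: Hydride reduction of the hindered acid to the primary alcohol leaves ethers, acetals and alkenes untouched and prepares the less encumbered aldehyde for aryl addition.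

**Step 10**
Reactants: 17 [(1S,2R,6S)-2-[2,6-bis(allyloxy)-4-(methoxymethoxy)phenyl]-6-[4-(methoxymethoxy)phenyl]-4-methylcyclohex-3-en-1-yl]methanol
Product: 19 (1R,2R,6S)-2-[2,6-bis(allyloxy)-4-(methoxymethoxy)phenyl]-6-[4-(methoxymethoxy)phenyl]-4-methylcyclohex-3-ene-1-carbaldehyde (formyl trans to both aryl groups), via all-cis aldehyde 18 (not isolated)
Conditions: DMP, pyridine, CH2Cl2, 0 °C → rt; aqueous Na2S2O3/NaHCO3 wash; then DBU (0.3 equiv), CH2Cl2, rt
Reagents that add atoms: none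
Why: Periodinane oxidation gives aldehyde 18 with an axial formyl group between two equatorial aryl rings; base-catalysed epimerisation through the enol should then relax D4 to the all-equatorial isomer, setting the last ring D centre under thermodynamic control.

**Step 11**
Reactants: 19 (1R,2R,6S)-2-[2,6-bis(allyloxy)-4-(methoxymethoxy)phenyl]-6-[4-(methoxymethoxy)phenyl]-4-methylcyclohex-3-ene-1-carbaldehyde
Product: 20 (1R,2R,6S)-2-[2,6-bis(allyloxy)-3-bromo-4-(methoxymethoxy)phenyl]-6-[4-(methoxymethoxy)phenyl]-4-methylcyclohex-3-ene-1-carbaldehyde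
Conditions: NBS (1.0 equiv), CH2Cl2, −78 → −40 °C, dark
Reagents that add atoms: N-bromosuccinimide, O=C1CCC(=O)N1Br
Why: Electrophilic aromatic bromination; the trioxygenated ring is by far the most nucleophilic π-system and its two free positions are constitutionally equivalent, so one equivalent at low temperature should spare the anisole-type ring and the alkenes.

**Step 12**
Reactants: 21 resorcinol
Product: 22 1,3-bis(methoxymethoxy)benzene
Conditions: NaH, MOMCl, DMF, 0 °C → rt
Reagents that add atoms: chloromethyl methyl ether (MOMCl), COCCl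
Why: Williamson-type protection of both phenols installs the groups that direct the two later ortho-metalations.

**Step 13**
Reactants: 22 1,3-bis(methoxymethoxy)benzene
Product: 24 1,3-bis(methoxymethoxy)-2-(3-methylbut-2-en-1-yl)benzene, via 2-lithio arene 23 (not isolated)
Conditions: n-BuLi, THF, 0 °C; CuBr·SMe2 (10 mol %), prenyl bromide, −78 °C → rt
Reagents that add atoms: prenyl bromide, CC(C)=CCBr
Why: Directed ortho-metalation at the position between the two MOM ethers followed by copper-assisted SN2 alkylation places the prenyl group regiospecifically.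

**Step 14**
Reactants: 24 1,3-bis(methoxymethoxy)-2-(3-methylbut-2-en-1-yl)benzene; 20 (1R,2R,6S)-2-[2,6-bis(allyloxy)-3-bromo-4-(methoxymethoxy)phenyl]-6-[4-(methoxymethoxy)phenyl]-4-methylcyclohex-3-ene-1-carbaldehyde
Product: 26 [2,4-bis(methoxymethoxy)-3-prenylphenyl][(1R,2R,6S)-2-[2,6-bis(allyloxy)-3-bromo-4-(methoxymethoxy)phenyl]-6-[4-(methoxymethoxy)phenyl]-4-methylcyclohex-3-en-1-yl]methanol (both carbinol epimers), via aryllithium 25 (not isolated)
Conditions: 24 (1.6 equiv), n-BuLi (1.5 equiv), TMEDA, THF, 0 °C, 1 h; then 20, −78 °C; H2O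
Reagents that add atoms: none
Why: MOM-directed ortho-lithiation at C4 of 24 and 1,2-addition to the aldehyde; at −78 °C carbonyl addition is far faster than aryl–aryl bromine–lithium exchange, and the carbinol configuration is irrelevant because it is oxidised in step 16.

**Step 15**
Reactants: 26 [2,4-bis(methoxymethoxy)-3-prenylphenyl][(1R,2R,6S)-2-[2,6-bis(allyloxy)-3-bromo-4-(methoxymethoxy)phenyl]-6-[4-(methoxymethoxy)phenyl]-4-methylcyclohex-3-en-1-yl]methanol; 27 5-methylhex-4-enal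
Product: 29 1-[2,4-bis(allyloxy)-3-[(1R,5S,6R)-6-[[2,4-bis(methoxymethoxy)-3-prenylphenyl](hydroxy)methyl]-5-[4-(methoxymethoxy)phenyl]-3-methylcyclohex-2-en-1-yl]-6-(methoxymethoxy)phenyl]-5-methylhex-4-en-1-ol (carbinol epimers), via dilithio species 28 (not isolated)
Conditions: t-BuLi (3.1 equiv), THF, −78 °C, 10 min; then 27 (3 equiv), −78 °C; H2O
Reagents that add atoms: none
Why: After deprotonation of the hydroxyl, bromine–lithium exchange gives an aryllithium held between two ether oxygens that adds to the aldehyde; kept at −78 °C it should neither cyclise onto the neighbouring allyl ether nor abstract ring protons.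

**Step 16**
Reactants: 29 1-[2,4-bis(allyloxy)-3-[(1R,5S,6R)-6-[[2,4-bis(methoxymethoxy)-3-prenylphenyl](hydroxy)methyl]-5-[4-(methoxymethoxy)phenyl]-3-methylcyclohex-2-en-1-yl]-6-(methoxymethoxy)phenyl]-5-methylhex-4-en-1-ol
Product: 30 1-[2,4-bis(allyloxy)-3-[(1R,5S,6R)-6-[2,4-bis(methoxymethoxy)-3-prenylbenzoyl]-5-[4-(methoxymethoxy)phenyl]-3-methylcyclohex-2-en-1-yl]-6-(methoxymethoxy)phenyl]-5-methylhex-4-en-1-one
Conditions: DMP (3 equiv), pyridine, CH2Cl2, 0 °C → rt
Reagents that add atoms: none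
Why: Buffered periodinane oxidation converts both benzylic carbinols into aryl ketones without ionising the electron-rich benzylic alcohol, so all carbinol epimers converge on one compound with D4 in its thermodynamic configuration.

**Step 17**
Reactants: 30 1-[2,4-bis(allyloxy)-3-[(1R,5S,6R)-6-[2,4-bis(methoxymethoxy)-3-prenylbenzoyl]-5-[4-(methoxymethoxy)phenyl]-3-methylcyclohex-2-en-1-yl]-6-(methoxymethoxy)phenyl]-5-methylhex-4-en-1-one
Product: 31 1-[3-[(1R,5S,6R)-6-[2,4-bis(methoxymethoxy)-3-prenylbenzoyl]-5-[4-(methoxymethoxy)phenyl]-3-methylcyclohex-2-en-1-yl]-2,4-dihydroxy-6-(methoxymethoxy)phenyl]-5-methylhex-4-en-1-one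
Conditions: Pd(PPh3)4 (5 mol %), morpholine, THF, rt
Reagents that add atoms: none
Why: Tsuji–Trost deallylation; zerovalent palladium ionises the aryl allyl ethers and morpholine captures the π-allyl fragment, freeing only the two phenols that flank the cyclohexenyl-bearing carbon while MOM ethers, ketones and trisubstituted alkenes stay inert.

**Step 18**
Reactants: 32 2,4-dihydroxybenzoic acid
Product: 34 2,4-bis(methoxymethoxy)benzoic acid, via MOM ester 33 (not isolated)
Conditions: MOMCl (3.5 equiv), i-Pr2NEt, CH2Cl2, 0 °C → rt; then LiOH, THF/MeOH/H2O, rt; 1 M HCl to pH 4, 0 °C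
Reagents that add atoms: chloromethyl methyl ether (MOMCl), COCCl
Why: Exhaustive MOM alkylation followed by saponification of the labile acetal ester returns the ring B acid with both phenols masked.

**Step 19**
Reactants: 31 1-[3-[(1R,5S,6R)-6-[2,4-bis(methoxymethoxy)-3-prenylbenzoyl]-5-[4-(methoxymethoxy)phenyl]-3-methylcyclohex-2-en-1-yl]-2,4-dihydroxy-6-(methoxymethoxy)phenyl]-5-methylhex-4-en-1-one; 34 2,4-bis(methoxymethoxy)benzoic acid
Product: 35 2-[(1R,5S,6R)-6-[2,4-bis(methoxymethoxy)-3-prenylbenzoyl]-5-[4-(methoxymethoxy)phenyl]-3-methylcyclohex-2-en-1-yl]-5-(methoxymethoxy)-4-(5-methylhex-4-enoyl)-1,3-phenylene bis[2,4-bis(methoxymethoxy)benzoate]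
Conditions: 34 (2.6 equiv), EDCI·HCl, DMAP, CH2Cl2, rt
Reagents that add atoms: none
Why: Steglich esterification acylates both phenols; the ester next to the hexenoyl ketone is the acyl donor of the next step and the other is a temporary protecting group.

**Step 20**
Reactants: 35 2-[(1R,5S,6R)-6-[2,4-bis(methoxymethoxy)-3-prenylbenzoyl]-5-[4-(methoxymethoxy)phenyl]-3-methylcyclohex-2-en-1-yl]-5-(methoxymethoxy)-4-(5-methylhex-4-enoyl)-1,3-phenylene bis[2,4-bis(methoxymethoxy)benzoate]
Product: 37 1-[2,4-bis(methoxymethoxy)phenyl]-3-[3-[(1R,5S,6R)-6-[2,4-bis(methoxymethoxy)-3-prenylbenzoyl]-5-[4-(methoxymethoxy)phenyl]-3-methylcyclohex-2-en-1-yl]-2,4-dihydroxy-6-(methoxymethoxy)phenyl]-2-prenylpropane-1,3-dione, via monoaroyl diketone 36 (not isolated)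
Conditions: LiN(SiMe3)2 (4 equiv), THF, −78 → 0 °C; then MeOH, K2CO3, rt; H2O
Reagents that add atoms: none
Why: Baker–Venkataraman rearrangement; the methylene enolate of the hexenoyl ketone attacks the neighbouring aryl ester through a six-membered transition state and the resulting β-diketonate drives the transfer (the flanked tertiary position next to the ring E ketone cannot form such an anion), after which methoxide removes the spectator aroyl group and keeps D4 at equilibrium.

**Step 21**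
Reactants: 37 1-[2,4-bis(methoxymethoxy)phenyl]-3-[3-[(1R,5S,6R)-6-[2,4-bis(methoxymethoxy)-3-prenylbenzoyl]-5-[4-(methoxymethoxy)phenyl]-3-methylcyclohex-2-en-1-yl]-2,4-dihydroxy-6-(methoxymethoxy)phenyl]-2-prenylpropane-1,3-dione
Product: 39 8-[(1R,5S,6R)-6-[2,4-dihydroxy-3-(3-methylbut-2-en-1-yl)benzoyl]-5-(4-hydroxyphenyl)-3-methylcyclohex-2-en-1-yl]-2-(2,4-dihydroxyphenyl)-5,7-dihydroxy-3-(3-methylbut-2-en-1-yl)-4H-chromen-4-one, via hexa-MOM flavone 38 (not isolated)
Conditions: 0.1 M HCl, MeOH, rt; then 3 M HCl, MeOH, 50 °C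
Reagents that add atoms: none
Why: Acid-catalysed cyclodehydration through the only free phenol ortho to the diketone (the other ortho oxygen is still a MOM ether, which fixes the 8-substituted regiochemistry) closes ring C, and acetal exchange with methanol then removes the six MOM groups.

**Compound list**

1 | (E)-4-(4-hydroxyphenyl)but-3-en-2-one | CC(=O)/C=C/c1ccc(O)cc1 | starting material
2 | (E)-4-[4-(methoxymethoxy)phenyl]but-3-en-2-one | CC(=O)/C=C/c1ccc(OCOC)cc1 | intermediate
3 | dimethyl malonate | COC(=O)CC(=O)OC | starting material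
4 | dimethyl 2-[(1S)-1-[4-(methoxymethoxy)phenyl]-3-oxobutyl]malonate | COC(=O)C(C(=O)OC)[C@@H](c1ccc(OCOC)cc1)CC(C)=O | intermediate
5 | methyl (3S)-3-[4-(methoxymethoxy)phenyl]-5-oxohexanoate | COC(=O)C[C@@H](c1ccc(OCOC)cc1)CC(C)=O | intermediate
6 | 2,4,6-trihydroxybenzaldehyde | O=Cc1c(O)cc(O)cc1O | starting material
7 | 2,6-dihydroxy-4-(methoxymethoxy)benzaldehyde | O=Cc1c(O)cc(OCOC)cc1O | intermediate
8 | 2,6-bis(allyloxy)-4-(methoxymethoxy)benzaldehyde | O=Cc1c(OCC=C)cc(OCOC)cc1OCC=C | intermediate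
9 | 2-[(E)-2-iodoethenyl]-5-(methoxymethoxy)-1,3-bis(allyloxy)benzene | I/C=C/c1c(OCC=C)cc(OCOC)cc1OCC=C | intermediate
10 | (E)-2-[2,6-bis(allyloxy)-4-(methoxymethoxy)phenyl]ethenyllithium, formed in situ | [Li]/C=C/c1c(OCC=C)cc(OCOC)cc1OCC=C | intermediate
11 | (E)-2-[2,6-bis(allyloxy)-4-(methoxymethoxy)phenyl]ethenylcerium dichloride, formed in situ | Cl[Ce](Cl)/C=C/c1c(OCC=C)cc(OCOC)cc1OCC=C | intermediate
12 | methyl (3S,5R,6E)-7-[2,6-bis(allyloxy)-4-(methoxymethoxy)phenyl]-5-hydroxy-3-[4-(methoxymethoxy)phenyl]-5-methylhept-6-enoate, present as its metal alkoxide (drawn as the alcohol) | COC(=O)C[C@@H](c1ccc(OCOC)cc1)C[C@@](C)(O)/C=C/c1c(OCC=C)cc(OCOC)cc1OCC=C | intermediate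
13 | (4S,6R)-6-{(E)-2-[2,6-bis(allyloxy)-4-(methoxymethoxy)phenyl]ethenyl}-4-[4-(methoxymethoxy)phenyl]-6-methyloxan-2-one | O=C1C[C@@H](c2ccc(OCOC)cc2)C[C@](C)(/C=C/c2c(OCC=C)cc(OCOC)cc2OCC=C)O1 | intermediate
14 | trimethylsilyl ketene acetal of 13, (2R,4S)-2-alkenyl-2-methyl-4-aryl-6-(trimethylsilyloxy)-3,4-dihydro-2H-pyran, formed in situ | C[Si](C)(C)OC1=C[C@@H](c2ccc(OCOC)cc2)C[C@](C)(/C=C/c2c(OCC=C)cc(OCOC)cc2OCC=C)O1 | intermediate
15 | trimethylsilyl (1S,2R,6S)-2-[2,6-bis(allyloxy)-4-(methoxymethoxy)phenyl]-6-[4-(methoxymethoxy)phenyl]-4-methylcyclohex-3-ene-1-carboxylate, formed in situ | C[Si](C)(C)OC(=O)[C@H]1[C@@H](c2ccc(OCOC)cc2)CC(C)=C[C@H]1c1c(OCC=C)cc(OCOC)cc1OCC=C | intermediate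
16 | (1S,2R,6S)-2-[2,6-bis(allyloxy)-4-(methoxymethoxy)phenyl]-6-[4-(methoxymethoxy)phenyl]-4-methylcyclohex-3-ene-1-carboxylic acid (all-cis) | OC(=O)[C@H]1[C@@H](c2ccc(OCOC)cc2)CC(C)=C[C@H]1c1c(OCC=C)cc(OCOC)cc1OCC=C | intermediate
17 | [(1S,2R,6S)-2-[2,6-bis(allyloxy)-4-(methoxymethoxy)phenyl]-6-[4-(methoxymethoxy)phenyl]-4-methylcyclohex-3-en-1-yl]methanol | OC[C@H]1[C@@H](c2ccc(OCOC)cc2)CC(C)=C[C@H]1c1c(OCC=C)cc(OCOC)cc1OCC=C | intermediate
18 | (1S,2R,6S)-2-[2,6-bis(allyloxy)-4-(methoxymethoxy)phenyl]-6-[4-(methoxymethoxy)phenyl]-4-methylcyclohex-3-ene-1-carbaldehyde (all-cis), not isolated | O=C[C@H]1[C@@H](c2ccc(OCOC)cc2)CC(C)=C[C@H]1c1c(OCC=C)cc(OCOC)cc1OCC=C | intermediate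
19 | (1R,2R,6S)-2-[2,6-bis(allyloxy)-4-(methoxymethoxy)phenyl]-6-[4-(methoxymethoxy)phenyl]-4-methylcyclohex-3-ene-1-carbaldehyde (formyl trans to both aryl groups) | O=C[C@@H]1[C@@H](c2ccc(OCOC)cc2)CC(C)=C[C@H]1c1c(OCC=C)cc(OCOC)cc1OCC=C | intermediate
20 | (1R,2R,6S)-2-[2,6-bis(allyloxy)-3-bromo-4-(methoxymethoxy)phenyl]-6-[4-(methoxymethoxy)phenyl]-4-methylcyclohex-3-ene-1-carbaldehyde | O=C[C@@H]1[C@@H](c2ccc(OCOC)cc2)CC(C)=C[C@H]1c1c(OCC=C)cc(OCOC)c(Br)c1OCC=C | intermediate
21 | resorcinol | Oc1cccc(O)c1 | starting material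
22 | 1,3-bis(methoxymethoxy)benzene | COCOc1cccc(OCOC)c1 | intermediate
23 | 2,6-bis(methoxymethoxy)phenyllithium, formed in situ | [Li]c1c(OCOC)cccc1OCOC | intermediate
24 | 1,3-bis(methoxymethoxy)-2-(3-methylbut-2-en-1-yl)benzene | CC(C)=CCc1c(OCOC)cccc1OCOC | intermediate
25 | 2,4-bis(methoxymethoxy)-3-(3-methylbut-2-en-1-yl)phenyllithium, formed in situ | [Li]c1ccc(OCOC)c(CC=C(C)C)c1OCOC | intermediate
26 | [2,4-bis(methoxymethoxy)-3-prenylphenyl][(1R,2R,6S)-2-[2,6-bis(allyloxy)-3-bromo-4-(methoxymethoxy)phenyl]-6-[4-(methoxymethoxy)phenyl]-4-methylcyclohex-3-en-1-yl]methanol, both carbinol epimers | OC(c1ccc(OCOC)c(CC=C(C)C)c1OCOC)[C@@H]1[C@@H](c2ccc(OCOC)cc2)CC(C)=C[C@H]1c1c(OCC=C)cc(OCOC)c(Br)c1OCC=C | intermediate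
27 | 5-methylhex-4-enal | CC(C)=CCCC=O | starting material
28 | lithium alkoxide of 26 carrying lithium in place of bromine, formed in situ | [Li]OC(c1ccc(OCOC)c(CC=C(C)C)c1OCOC)[C@@H]1[C@@H](c2ccc(OCOC)cc2)CC(C)=C[C@H]1c1c(OCC=C)cc(OCOC)c([Li])c1OCC=C | intermediate
29 | 1-[2,4-bis(allyloxy)-3-[(1R,5S,6R)-6-[[2,4-bis(methoxymethoxy)-3-prenylphenyl](hydroxy)methyl]-5-[4-(methoxymethoxy)phenyl]-3-methylcyclohex-2-en-1-yl]-6-(methoxymethoxy)phenyl]-5-methylhex-4-en-1-ol, carbinol epimers | OC(c1ccc(OCOC)c(CC=C(C)C)c1OCOC)[C@@H]1[C@@H](c2ccc(OCOC)cc2)CC(C)=C[C@H]1c1c(OCC=C)cc(OCOC)c(C(O)CCC=C(C)C)c1OCC=C | intermediate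
30 | 1-[2,4-bis(allyloxy)-3-[(1R,5S,6R)-6-[2,4-bis(methoxymethoxy)-3-prenylbenzoyl]-5-[4-(methoxymethoxy)phenyl]-3-methylcyclohex-2-en-1-yl]-6-(methoxymethoxy)phenyl]-5-methylhex-4-en-1-one | O=C(c1ccc(OCOC)c(CC=C(C)C)c1OCOC)[C@@H]1[C@@H](c2ccc(OCOC)cc2)CC(C)=C[C@H]1c1c(OCC=C)cc(OCOC)c(C(=O)CCC=C(C)C)c1OCC=C | intermediate
31 | 1-[3-[(1R,5S,6R)-6-[2,4-bis(methoxymethoxy)-3-prenylbenzoyl]-5-[4-(methoxymethoxy)phenyl]-3-methylcyclohex-2-en-1-yl]-2,4-dihydroxy-6-(methoxymethoxy)phenyl]-5-methylhex-4-en-1-one | O=C(c1ccc(OCOC)c(CC=C(C)C)c1OCOC)[C@@H]1[C@@H](c2ccc(OCOC)cc2)CC(C)=C[C@H]1c1c(O)cc(OCOC)c(C(=O)CCC=C(C)C)c1O | intermediate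
32 | 2,4-dihydroxybenzoic acid | OC(=O)c1ccc(O)cc1O | starting material
33 | methoxymethyl 2,4-bis(methoxymethoxy)benzoate, not isolated | COCOC(=O)c1ccc(OCOC)cc1OCOC | intermediate
34 | 2,4-bis(methoxymethoxy)benzoic acid | OC(=O)c1ccc(OCOC)cc1OCOC | intermediate
35 | 2-[(1R,5S,6R)-6-[2,4-bis(methoxymethoxy)-3-prenylbenzoyl]-5-[4-(methoxymethoxy)phenyl]-3-methylcyclohex-2-en-1-yl]-5-(methoxymethoxy)-4-(5-methylhex-4-enoyl)-1,3-phenylene bis[2,4-bis(methoxymethoxy)benzoate] | O=C(c1ccc(OCOC)c(CC=C(C)C)c1OCOC)[C@@H]1[C@@H](c2ccc(OCOC)cc2)CC(C)=C[C@H]1c1c(OC(=O)c2ccc(OCOC)cc2OCOC)cc(OCOC)c(C(=O)CCC=C(C)C)c1OC(=O)c1ccc(OCOC)cc1OCOC | intermediate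
36 | 1-[2,4-bis(methoxymethoxy)phenyl]-3-[4-[2,4-bis(methoxymethoxy)benzoyloxy]-3-[(1R,5S,6R)-6-[2,4-bis(methoxymethoxy)-3-prenylbenzoyl]-5-[4-(methoxymethoxy)phenyl]-3-methylcyclohex-2-en-1-yl]-2-hydroxy-6-(methoxymethoxy)phenyl]-2-prenylpropane-1,3-dione, not isolated | O=C(c1ccc(OCOC)c(CC=C(C)C)c1OCOC)[C@@H]1[C@@H](c2ccc(OCOC)cc2)CC(C)=C[C@H]1c1c(OC(=O)c2ccc(OCOC)cc2OCOC)cc(OCOC)c(C(=O)C(CC=C(C)C)C(=O)c2ccc(OCOC)cc2OCOC)c1O | intermediate
37 | 1-[2,4-bis(methoxymethoxy)phenyl]-3-[3-[(1R,5S,6R)-6-[2,4-bis(methoxymethoxy)-3-prenylbenzoyl]-5-[4-(methoxymethoxy)phenyl]-3-methylcyclohex-2-en-1-yl]-2,4-dihydroxy-6-(methoxymethoxy)phenyl]-2-prenylpropane-1,3-dione | O=C(c1ccc(OCOC)c(CC=C(C)C)c1OCOC)[C@@H]1[C@@H](c2ccc(OCOC)cc2)CC(C)=C[C@H]1c1c(O)cc(OCOC)c(C(=O)C(CC=C(C)C)C(=O)c2ccc(OCOC)cc2OCOC)c1O | intermediate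
38 | 8-[(1R,5S,6R)-6-[2,4-bis(methoxymethoxy)-3-prenylbenzoyl]-5-[4-(methoxymethoxy)phenyl]-3-methylcyclohex-2-en-1-yl]-2-[2,4-bis(methoxymethoxy)phenyl]-7-hydroxy-5-(methoxymethoxy)-3-prenyl-4H-chromen-4-one, not isolated | O=C(c1ccc(OCOC)c(CC=C(C)C)c1OCOC)[C@@H]1[C@@H](c2ccc(OCOC)cc2)CC(C)=C[C@H]1c1c(O)cc(OCOC)c2c(=O)c(CC=C(C)C)c(-c3ccc(OCOC)cc3OCOC)oc12 | intermediate
39 | 8-[(1R,5S,6R)-6-[2,4-dihydroxy-3-(3-methylbut-2-en-1-yl)benzoyl]-5-(4-hydroxyphenyl)-3-methylcyclohex-2-en-1-yl]-2-(2,4-dihydroxyphenyl)-5,7-dihydroxy-3-(3-methylbut-2-en-1-yl)-4H-chromen-4-one | CC(C)=CCc1c(O)ccc(C(=O)[C@@H]2[C@@H](c3ccc(O)cc3)CC(C)=C[C@H]2c2c(O)cc(O)c3c(=O)c(CC=C(C)C)c(-c4ccc(O)cc4O)oc23)c1O | target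

**Totals**

Total step count: 21. Longest linear sequence: 15 steps (steps 4–11, 14–17 and 19–21 from 6; equally steps 1–3, 7–11, 14–17 and 19–21 from 1).

**Steps most likely to fail**

Step 7. The alkenylcerium reagent meets a ketone that has no facial bias, so much of the material may end as the unwanted C6 epimer, and the tertiary allylic C–O bond next to the electron-rich arene may ionise during purification. The fallback sets C6 first and C4 second. It sets out from aldehyde 8. Claisen–Schmidt condensation with acetone (aqueous NaOH) should give (E)-4-[2,6-bis(allyloxy)-4-(methoxymethoxy)phenyl]but-3-en-2-one F1. Enantioselective propargylation of its methyl ketone with allenylboronic acid pinacol ester under a chiral 3,3'-dibromo-BINOL catalyst should give the (R)-configured tertiary alcohol (3R,1E)-1-[2,6-bis(allyloxy)-4-(methoxymethoxy)phenyl]-3-methylhex-1-en-5-yn-3-ol F2. Double deprotonation with n-BuLi and carboxylation with CO2 gives (5R,6E)-7-[2,6-bis(allyloxy)-4-(methoxymethoxy)phenyl]-5-hydroxy-5-methylhept-6-en-2-ynoic acid F3. Semi-hydrogenation over Pd/CaCO3 poisoned with Pb(OAc)2 and quinoline gives the (2Z,5R,6E)-hydroxy dienoic acid F4, which is lactonised with EDCI to (6R)-6-{(E)-2-[2,6-bis(allyloxy)-4-(methoxymethoxy)phenyl]ethenyl}-6-methyl-5,6-dihydro-2H-pyran-2-one F5. A Hayashi–Miyaura addition of 4-(methoxymethoxy)phenylboronic acid ([Rh(OH)(cod)]2 with the BINAP enantiomer that delivers the aryl group anti to the alkenyl substituent, dioxane/H2O, 35 °C) then sets C4 under catalyst control and comes back to the route at lactone 13. Steps 1–3, 6 and 7 are then not needed.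

Step 20. The intramolecular acyl transfer may be slow at an enolate flanked by two ortho substituents, enolisation may occur at the ring E ketone instead, and the ester it depends on may form incompletely at the hindered, hydrogen-bonded phenol in step 19. The fallback replaces acyl transfer by an intermolecular C-acylation that needs no phenol ester. It sets out from 30. Acid 34 is converted with 1H-benzotriazole and EDCI into (1H-benzotriazol-1-yl)[2,4-bis(methoxymethoxy)phenyl]methanone F6. Soft enolisation of the hexenoyl ketone of 30 with MgBr2·OEt2 and i-Pr2NEt in CH2Cl2 and acylation by F6 should give the allyl-protected β-diketone 1-[2,4-bis(allyloxy)-3-[(1R,5S,6R)-6-[2,4-bis(methoxymethoxy)-3-prenylbenzoyl]-5-[4-(methoxymethoxy)phenyl]-3-methylcyclohex-2-en-1-yl]-6-(methoxymethoxy)phenyl]-3-[2,4-bis(methoxymethoxy)phenyl]-2-prenylpropane-1,3-dione F7. Deallylation with Pd(PPh3)4 and morpholine then comes back to the route at 37, bypassing steps 17, 19 and 20.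

Step 21. While the slower MOM ethers are still being cleaved, a prenyl double bond may be protonated and captured by its neighbouring phenol (chroman formation) or by methanol. The fallback separates ring closure from deprotection and removes the acetals without a protic acid. It sets out from 37. Catalytic pyridinium p-toluenesulfonate in toluene at 40 °C closes ring C, and hexa-MOM flavone 38 is isolated. Me3SiOTf and 2,2'-bipyridyl in CH2Cl2 at 0 °C exchange each aryl MOM ether for a silyl ether and silylate the free 7-OH, giving the heptakis(trimethylsilyl) ether of the target F8. Addition of water hydrolyses the aryl silyl ethers and comes back to the route at 39.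

**Further compounds**

F1 | step 7 | (E)-4-[2,6-bis(allyloxy)-4-(methoxymethoxy)phenyl]but-3-en-2-one | CC(=O)/C=C/c1c(OCC=C)cc(OCOC)cc1OCC=C
F2 | step 7 | (3R,1E)-1-[2,6-bis(allyloxy)-4-(methoxymethoxy)phenyl]-3-methylhex-1-en-5-yn-3-ol | C#CC[C@@](C)(O)/C=C/c1c(OCC=C)cc(OCOC)cc1OCC=C
F3 | step 7 | (5R,6E)-7-[2,6-bis(allyloxy)-4-(methoxymethoxy)phenyl]-5-hydroxy-5-methylhept-6-en-2-ynoic acid | OC(=O)C#CC[C@@](C)(O)/C=C/c1c(OCC=C)cc(OCOC)cc1OCC=C
F4 | step 7 | (2Z,5R,6E)-7-[2,6-bis(allyloxy)-4-(methoxymethoxy)phenyl]-5-hydroxy-5-methylhepta-2,6-dienoic acid | OC(=O)/C=C\C[C@@](C)(O)/C=C/c1c(OCC=C)cc(OCOC)cc1OCC=C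
F5 | step 7 | (6R)-6-{(E)-2-[2,6-bis(allyloxy)-4-(methoxymethoxy)phenyl]ethenyl}-6-methyl-5,6-dihydro-2H-pyran-2-one | O=C1C=CC[C@](C)(/C=C/c2c(OCC=C)cc(OCOC)cc2OCC=C)O1
F6 | step 20 | (1H-benzotriazol-1-yl)[2,4-bis(methoxymethoxy)phenyl]methanone | O=C(c1ccc(OCOC)cc1OCOC)n1nnc2ccccc12
F7 | step 20 | 1-[2,4-bis(allyloxy)-3-[(1R,5S,6R)-6-[2,4-bis(methoxymethoxy)-3-prenylbenzoyl]-5-[4-(methoxymethoxy)phenyl]-3-methylcyclohex-2-en-1-yl]-6-(methoxymethoxy)phenyl]-3-[2,4-bis(methoxymethoxy)phenyl]-2-prenylpropane-1,3-dione | O=C(c1ccc(OCOC)c(CC=C(C)C)c1OCOC)[C@@H]1[C@@H](c2ccc(OCOC)cc2)CC(C)=C[C@H]1c1c(OCC=C)cc(OCOC)c(C(=O)C(CC=C(C)C)C(=O)c2ccc(OCOC)cc2OCOC)c1OCC=C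
F8 | step 21 | heptakis(trimethylsilyl) ether of 39 | CC(C)=CCc1c(O[Si](C)(C)C)ccc(C(=O)[C@@H]2[C@@H](c3ccc(O[Si](C)(C)C)cc3)CC(C)=C[C@H]2c2c(O[Si](C)(C)C)cc(O[Si](C)(C)C)c3c(=O)c(CC=C(C)C)c(-c4ccc(O[Si](C)(C)C)cc4O[Si](C)(C)C)oc23)c1O[Si](C)(C)C
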